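The ratio of Z to Q in the alder charge, 80.0 %, is the ceiling on the share asked for: each G takes one Z, so Z is the limiting reagent.

in all of them: Z 0.0800 M
- ash: Q 0.100 M
- elm: Q 0.300 M
- alder: Q 0.100 M; time 72 min

- ash run (time / min: [G] / M): 0.96: 7 × 10⁻⁴; 1.6: 6 × 10⁻⁴; 2.8: 0.0052; 4.8: 0.0113; 8.2: 0.0213; 14: 0.0383; 24: 0.0580
- elm run (time / min: [G] / M): 0.96: 0.0022; 1.6: 0.0056; 2.8: 0.0165; 4.8: 0.0374; 8.2: 0.0664; 14: 0.0795; 24: 0.0800

(readings scatter by 8 × 10⁻⁴ M)

- the power of [Q] that the first rate follows, about the charge of the ash run; measure it at two percent of Q made into G (one fixed amount of G, the same in the runs compared)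
- G in the alder run at 72 min, as a share of the Q charged

- Overall: Q + Z -> G.
- Constant volume, constant temperature.
- A reading of a species includes what of it is bound.
- "The second partner" is Z.
- An order is taken over about fifteen percent of the charge, up and down.

Alder has the charge of ash and runs longer, so I carry one number over from ash: the mean constant, the value of k in rate = k[Q][Z] that, held flat from time zero, lands on the ash reading at 24 min. It comes to 0.882 M⁻¹ min⁻¹.

I bracket alder with two extremes. In the first, Z doesn't matter and Q decays at first order with its own mean constant from that reading, 0.0361 min⁻¹. G then meets the Z charge at 44.5 min, earlier than 72 min, and alder ends on the ceiling. In the second, the rate follows [Q][Z] with the mean constant held flat, and alder reaches 74.2 %. I take that as my low end: the same reckoning stopped at 14 min of ash reads 0.602 M⁻¹ min⁻¹, lower than the mean constant, so in ash the reckoned constant climbs between those two readings. I commit to alder lying between the two.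

The forecast gives 0.65 (range 0.45 to 1) for the order and 80 % (range 75 % to 80 %) for alder, noting that “elm keeps running fast until Z is gone”.

The flask gives an order of 0.72 and 78.6 % for alder, above my low end and below the ceiling.

    Q + Z → L (0.8520 M⁻¹ min⁻¹)
    L → G (0.7620 min⁻¹)
    2 Z ⇌ Z2, settled at all times (16.00 M⁻¹)
    Q + Z + G → 2 G (23.04 M⁻² min⁻¹)

Put through the same formula, the alder result asks for a mean constant of 1.74 M⁻¹ min⁻¹ over 72 min, twice the ash value. The conversion of Q + Z + G into 2 G lifts alder: the alder run without that conversion ends at 68.1 %, not 78.6 %. In elm, the ash constant held flat puts a quarter of the Q at 12.8 min, and the elm flask is there sooner, at 10.6 min.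

The runs were generated by integration with made-up constants; noise was put on by code.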